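**Retrosynthetic overview**
1. Ring B (the 10-membered lactone) is closed last, by Shiina macrolactonisation of the C1 acid onto the C9 hydroxyl; the furyl-bearing carbon is then set by kinetic protonation and the silyl ether is removed.
2. Ring A (the γ-butyrolactone) arises by translactonisation: an organolithium (C7–C10) adds to the C6 lactone carbonyl of a Michael adduct, and the freed C3 oxygen re-closes onto the furylacetate ester.
3. The C4–Cα bond comes from a Michael addition of a furylacetate enolate to a (S)-butenolide, anti to its side chain; trans in that temporary ring becomes cis (C3/C4) in ring A.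
4. The butenolide comes from tert-butyl acetate and acrolein (aldol, lipase acrylation, small-ring metathesis); the furan donor comes from a Negishi coupling; (R)-butane-1,3-diol supplies both carbinol centres.
5. Order of rings: furan (bought), temporary butenolide, ring A, ring B.

Assumption: locants are macrolide C1 (lactone C=O) to C9 (methyl carbinol) and Cα for the furyl-bearing carbon; 17, 21, 22 and 24 are carried as epimer mixtures at Cα (no stereo label there), and methyl 2-(furan-2-yl)acetate is taken as a catalogue chemical.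

**Step 1**
Reactants: 1 (R)-butane-1,3-diol
Product: 2 (R)-4-iodobutan-2-ol
Conditions: PPh3, I2, imidazole, CH2Cl2, 0 °C
Reagents that add atoms: iodine, II
Why: Garegg–Samuelsson (Appel-type) iodination, in which the iodophosphonium reagent takes the unhindered primary hydroxyl far faster than the secondary one and leaves the chiral-pool stereocentre untouched.

**Step 2**
Reactants: 2 (R)-4-iodobutan-2-ol
Product: 3 tert-butyl{[(2R)-4-iodobutan-2-yl]oxy}diphenylsilane
Conditions: TBDPSCl, imidazole, DMF, rt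
Reagents that add atoms: tert-butyl(chloro)diphenylsilane, CC(C)(C)[Si](Cl)(c1ccccc1)c1ccccc1
Why: O-silylation giving an acid-stable silyl ether that will survive the TFA of step 11.

**Step 3**
Reactants: 4 methyl 2-(furan-2-yl)acetate
Product: 5 methyl 2-(5-bromofuran-2-yl)acetate
Conditions: NBS, DMF, 0 °C, dark
Reagents that add atoms: N-bromosuccinimide, O=C1CCC(=O)N1Br
Why: electrophilic aromatic bromination, which for a 2-substituted furan goes to the free α-position (C5); the product is used at once.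

**Step 4**
Reactants: 3 tert-butyl{[(2R)-4-iodobutan-2-yl]oxy}diphenylsilane, 5 methyl 2-(5-bromofuran-2-yl)acetate
Product: 7 methyl 2-{5-[(3R)-3-(tert-butyldiphenylsilyloxy)butyl]furan-2-yl}acetate, via alkylzinc iodide 6 (not isolated)
Conditions: 3, Zn dust, LiCl, THF, 40 °C; then 5, Pd(OAc)2 (2 mol%), SPhos (4 mol%), THF, rt
Reagents that add atoms: none
Why: Negishi sp3–sp2 cross-coupling, in which zinc inserts into the primary C–I bond and the weakly basic alkylzinc tolerates the acidic furylacetate ester and the silyl ether while the remote stereocentre is unaffected.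

**Step 5**
Reactants: 2 (R)-4-iodobutan-2-ol
Product: 8 tert-butyl{[(2R)-4-iodobutan-2-yl]oxy}dimethylsilane
Conditions: TBSCl, imidazole, DMF, rt
Reagents that add atoms: tert-butyl(chloro)dimethylsilane, CC(C)(C)[Si](C)(C)Cl
Why: O-silylation giving a silyl ether that withstands organolithium chemistry but is cleaved by TFA together with the tert-butyl ester in step 11.

**Step 6**
Reactants: 9 tert-butyl acetate, 10 acrolein
Product: 12 rac-tert-butyl 3-hydroxypent-4-enoate, via lithium enolate 11 (not isolated)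
Conditions: LiN(iPr)2, THF, −78 °C; then 10; AcOH
Reagents that add atoms: none
Why: aldol addition of a lithium ester enolate, which adds 1,2 to the enal at −78 °C; the racemate is resolved in step 7.

**Step 7**
Reactants: 12 rac-tert-butyl 3-hydroxypent-4-enoate, 13 vinyl acrylate
Product: 14 tert-butyl (3S)-3-(acryloyloxy)pent-4-enoate
Conditions: Burkholderia cepacia lipase (Amano lipase PS), MTBE, 30 °C, stopped near 45% conversion
Reagents that add atoms: none
Why: lipase-catalysed kinetic resolution by irreversible transesterification; by the Kazlauskas rule (vinyl as medium group, CH2CO2tBu as large group) the (S)-alcohol is acylated and is obtained directly as the acrylate, while the (R) half of 12 is left behind and separated.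

**Step 8**
Reactants: 14 tert-butyl (3S)-3-(acryloyloxy)pent-4-enoate
Product: 15 tert-butyl 2-[(2S)-5-oxo-2,5-dihydrofuran-2-yl]acetate
Conditions: second-generation Grubbs catalyst RuCl2(=CHPh)(PCy3)(H2IMes) (5 mol%), CH2Cl2 (0.01 M), 40 °C
Reagents that add atoms: none
Why: ring-closing metathesis of the acrylate with the vinyl group gives the butenolide with loss of ethene and without touching the C3 stereocentre.

**Step 9**
Reactants: 7 methyl 2-{5-[(3R)-3-(tert-butyldiphenylsilyloxy)butyl]furan-2-yl}acetate, 15 tert-butyl 2-[(2S)-5-oxo-2,5-dihydrofuran-2-yl]acetate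
Product: 17 tert-butyl 2-[(2S,3S)-3-{1-[5-((3R)-3-(tert-butyldiphenylsilyloxy)butyl)furan-2-yl]-2-methoxy-2-oxoethyl}-5-oxooxolan-2-yl]acetate (both Cα epimers), via lithium enolate 16 (not isolated)
Conditions: 7, LiN(iPr)2, THF, −78 °C; then 15, −78 °C; AcOH
Reagents that add atoms: none
Why: Michael addition of the stabilised furylacetate enolate to the butenolide, which occurs anti to the C3 side chain and so sets C4 as (S), trans in this ring.

**Step 10**
Reactants: 17 Michael adduct, 8 tert-butyl{[(2R)-4-iodobutan-2-yl]oxy}dimethylsilane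
Product: 21 tert-butyl 2-[(2S,3S)-3-[(5R)-5-(tert-butyldimethylsilyloxy)-2-oxohexyl]-4-{5-[(3R)-3-(tert-butyldiphenylsilyloxy)butyl]furan-2-yl}-5-oxooxolan-2-yl]acetate (both Cα epimers), via organolithium 18 (not isolated), via ester enolate 19 (not isolated), via lactol 20 (not isolated)
Conditions: 8, t-BuLi (2 equiv), Et2O, −78 °C; 17, LiN(SiMe3)2 (1.05 equiv), THF, −78 °C; mix at −78 °C; AcOH; then PPTS (cat.), toluene, 50 °C
Reagents that add atoms: none
Why: organolithium addition to a γ-lactone stops at the lactolate at −78 °C while the acidic furylacetate is masked as its enolate and the tert-butyl ester is too hindered; mild acid then lets the C3 hydroxyl of lactol 20 close onto the methyl ester (translactonisation, loss of MeOH), which turns the trans adduct into the cis C3/C4 lactone without touching either centre.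

**Step 11**
Reactants: 21 keto lactone tert-butyl ester
Product: 22 2-[(2S,3S)-4-{5-[(3R)-3-(tert-butyldiphenylsilyloxy)butyl]furan-2-yl}-3-[(5R)-5-hydroxy-2-oxohexyl]-5-oxooxolan-2-yl]acetic acid (both Cα epimers)
Conditions: TFA/CH2Cl2/H2O (10:30:1), 0 °C to rt; then THF/H2O
Reagents that add atoms: none
Why: acidolysis removes the tert-butyl ester (as isobutene) and the secondary TBS ether in one operation while the bulkier TBDPS ether survives; the aqueous finish reopens any cyclic enol ether formed from the γ-hydroxy ketone.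

**Step 12**
Reactants: 22 seco acid
Product: 24 TBDPS-protected macrolactone (ring B closed; 3S,4S,9R; both Cα epimers), via mixed anhydride 23 (not isolated)
Conditions: MNBA (1.5 equiv), DMAP (6 equiv), CH2Cl2, rt, 22 added over 12 h (final 1 mM)
Reagents that add atoms: none
Why: Shiina macrolactonisation, in which the mixed anhydride is relayed through the acylpyridinium to the C9 hydroxyl under high dilution, helped by the cis C2 and C5 arms on ring A; Cα merely equilibrates under the basic conditions and is set in step 13.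

**Step 13**
Reactants: 24 TBDPS-protected macrolactone
Product: 26 TBDPS ether of cordycicadin B (Cα S; furyl cis to C5 and C2), via lithium enolate 25 (not isolated)
Conditions: LiN(SiMe3)2 (1.1 equiv), THF, −78 °C; then 2,6-di-tert-butyl-4-methylphenol (3 equiv), −78 °C; AcOH
Reagents that add atoms: none
Why: kinetic protonation of a lactone enolate; one equivalent of the hindered amide settles on the most acidic site (the furyl-substituted lactone C–H, several pK units below the ketone and macrolactone α-hydrogens), and the bulky phenol protonates the open face opposite the C4–C5 and C3–C2 bonds, forcing the furyl group cis to them.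

**Step 14**
Reactants: 26 TBDPS ether of cordycicadin B
Product: 27 cordycicadin B
Conditions: HF·pyridine, pyridine, THF, 0 °C to rt
Reagents that add atoms: none
Why: fluoride-mediated desilylation under mildly acidic buffered conditions, which neither epimerises Cα nor triggers β-elimination across C2/C3.

**Compound list**
1 | (R)-butane-1,3-diol | C[C@@H](O)CCO | starting material
2 | (R)-4-iodobutan-2-ol | C[C@@H](O)CCI | intermediate
3 | tert-butyl{[(2R)-4-iodobutan-2-yl]oxy}diphenylsilane | C[C@@H](O[Si](c1ccccc1)(c1ccccc1)C(C)(C)C)CCI | intermediate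
4 | methyl 2-(furan-2-yl)acetate | COC(=O)Cc1ccco1 | starting material
5 | methyl 2-(5-bromofuran-2-yl)acetate | COC(=O)Cc1ccc(Br)o1 | intermediate
6 | {(3R)-3-[(tert-butyldiphenylsilyl)oxy]butyl}zinc iodide | C[C@@H](O[Si](c1ccccc1)(c1ccccc1)C(C)(C)C)CC[Zn]I | intermediate
7 | methyl 2-{5-[(3R)-3-(tert-butyldiphenylsilyloxy)butyl]furan-2-yl}acetate | COC(=O)Cc1ccc(CC[C@@H](C)O[Si](c2ccccc2)(c2ccccc2)C(C)(C)C)o1 | intermediate
8 | tert-butyl{[(2R)-4-iodobutan-2-yl]oxy}dimethylsilane | C[C@@H](O[Si](C)(C)C(C)(C)C)CCI | intermediate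
9 | tert-butyl acetate | CC(=O)OC(C)(C)C | starting material
10 | acrolein | C=CC=O | starting material
11 | lithium enolate of tert-butyl acetate | C=C(O[Li])OC(C)(C)C | intermediate
12 | rac-tert-butyl 3-hydroxypent-4-enoate | C=CC(O)CC(=O)OC(C)(C)C | intermediate
13 | vinyl acrylate | C=CC(=O)OC=C | starting material
14 | tert-butyl (3S)-3-(acryloyloxy)pent-4-enoate | C=C[C@H](CC(=O)OC(C)(C)C)OC(=O)C=C | intermediate
15 | tert-butyl 2-[(2S)-5-oxo-2,5-dihydrofuran-2-yl]acetate | O=C1C=C[C@H](CC(=O)OC(C)(C)C)O1 | intermediate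
16 | lithium enolate of 7 | COC(O[Li])=Cc1ccc(CC[C@@H](C)O[Si](c2ccccc2)(c2ccccc2)C(C)(C)C)o1 | intermediate
17 | tert-butyl 2-[(2S,3S)-3-{1-[5-((3R)-3-(tert-butyldiphenylsilyloxy)butyl)furan-2-yl]-2-methoxy-2-oxoethyl}-5-oxooxolan-2-yl]acetate, both Cα epimers | O=C1C[C@@H](C(C(=O)OC)c2ccc(CC[C@@H](C)O[Si](c3ccccc3)(c3ccccc3)C(C)(C)C)o2)[C@H](CC(=O)OC(C)(C)C)O1 | intermediate
18 | [(3R)-3-(tert-butyldimethylsilyloxy)butyl]lithium | C[C@@H](O[Si](C)(C)C(C)(C)C)CC[Li] | intermediate
19 | lithium ester enolate of 17 | O=C1C[C@@H](C(=C(O[Li])OC)c2ccc(CC[C@@H](C)O[Si](c3ccccc3)(c3ccccc3)C(C)(C)C)o2)[C@H](CC(=O)OC(C)(C)C)O1 | intermediate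
20 | lactol from 18 and 19: the 5-hydroxy-5-[(3R)-3-(tert-butyldimethylsilyloxy)butyl]oxolane analogue of 17, hemiketal and Cα epimers | C[C@@H](O[Si](C)(C)C(C)(C)C)CCC1(O)C[C@@H](C(C(=O)OC)c2ccc(CC[C@@H](C)O[Si](c3ccccc3)(c3ccccc3)C(C)(C)C)o2)[C@H](CC(=O)OC(C)(C)C)O1 | intermediate
21 | tert-butyl 2-[(2S,3S)-3-[(5R)-5-(tert-butyldimethylsilyloxy)-2-oxohexyl]-4-{5-[(3R)-3-(tert-butyldiphenylsilyloxy)butyl]furan-2-yl}-5-oxooxolan-2-yl]acetate, both Cα epimers | C[C@@H](O[Si](C)(C)C(C)(C)C)CCC(=O)C[C@@H]1[C@H](CC(=O)OC(C)(C)C)OC(=O)C1c1ccc(CC[C@@H](C)O[Si](c2ccccc2)(c2ccccc2)C(C)(C)C)o1 | intermediate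
22 | 2-[(2S,3S)-4-{5-[(3R)-3-(tert-butyldiphenylsilyloxy)butyl]furan-2-yl}-3-[(5R)-5-hydroxy-2-oxohexyl]-5-oxooxolan-2-yl]acetic acid, both Cα epimers | C[C@@H](O)CCC(=O)C[C@@H]1[C@H](CC(=O)O)OC(=O)C1c1ccc(CC[C@@H](C)O[Si](c2ccccc2)(c2ccccc2)C(C)(C)C)o1 | intermediate
23 | mixed anhydride of 22 with 2-methyl-6-nitrobenzoic acid | C[C@@H](O)CCC(=O)C[C@@H]1[C@H](CC(=O)OC(=O)c2c(C)cccc2[N+](=O)[O-])OC(=O)C1c1ccc(CC[C@@H](C)O[Si](c2ccccc2)(c2ccccc2)C(C)(C)C)o1 | intermediate
24 | TBDPS-protected macrolactone: 9R-methyl-6-oxo 10-membered lactone cis-fused at C3/C4 (S,S) to the α-furyl γ-butyrolactone, both Cα epimers | C[C@@H]1CCC(=O)C[C@@H]2[C@H](CC(=O)O1)OC(=O)C2c1ccc(CC[C@@H](C)O[Si](c3ccccc3)(c3ccccc3)C(C)(C)C)o1 | intermediate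
25 | lithium lactone enolate of 24 | C[C@@H]1CCC(=O)C[C@@H]2[C@H](CC(=O)O1)OC(O[Li])=C2c1ccc(CC[C@@H](C)O[Si](c3ccccc3)(c3ccccc3)C(C)(C)C)o1 | intermediate
26 | TBDPS ether of cordycicadin B (Cα S, all-cis on ring A) | C[C@@H]1CCC(=O)C[C@@H]2[C@H](CC(=O)O1)OC(=O)[C@@H]2c1ccc(CC[C@@H](C)O[Si](c3ccccc3)(c3ccccc3)C(C)(C)C)o1 | intermediate
27 | cordycicadin B | C[C@@H]1CCC(=O)C[C@@H]2[C@H](CC(=O)O1)OC(=O)[C@@H]2c1ccc(CC[C@@H](C)O)o1 | target

**Step count**
Total: 14 steps. Longest linear sequence: 9 steps (1 → 2 → 3 → 7 → 17 → 21 → 22 → 24 → 26 → 27; the branch from 9 and 10 through 12, 14, 15 is equally long), which is 9/14 of the total.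

**Three steps most likely to fail**

Step 12 (macrolactonisation). A 10-membered ring is entropically and enthalpically hard to close; dimer formation, β-elimination of the activated β-acyloxy acid and hemiketal formation of the γ-hydroxy ketone all compete. The fallback closes the ring by metathesis at C7=C8; it sets out from 17 and comes back at 24. Me2AlN(OMe)Me (from AlMe3 and MeNH(OMe)·HCl, CH2Cl2, 0 °C) opens the lactone of 17, and the freed C3 alkoxide closes onto the methyl ester to give the Weinreb amide lactone F1. TFA in CH2Cl2 removes the tert-butyl ester to give the Weinreb amide acid F2. EDC·HCl and DMAP with commercial (R)-but-3-en-2-ol give the butenyl ester F3. LiN(SiMe3)2 (1 equiv, to mask the lactone as its enolate) followed by CH2=CHMgBr in THF at −78 °C converts the amide into the vinyl ketone diene F4. Ring-closing metathesis with the second-generation Hoveyda–Grubbs catalyst RuCl2(=CH-C6H4-2-OiPr)(H2IMes) in toluene at 80 °C and 1 mM gives the macrocyclic enone F5 (alkene geometry immaterial). H2 (1 atm) over Pd/C in EtOAc saturates the enone alkene and delivers 24.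

Step 13 (kinetic protonation). The face selectivity may be modest, and the ketone or the macrolactone could be enolised competitively. The fallback replaces proton transfer by hydrogen-atom transfer; it sets out from 24 and comes back at 26. LiN(SiMe3)2 then PhSeCl at −78 °C gives the α-phenylselanyl lactone F6. Bu3SnH with Et3B/air in toluene at −78 °C to rt cleaves the C–Se bond, and the planar Cα radical takes hydrogen from the stannane on the open face, giving 26 under neutral conditions that leave the ketone alone.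

Step 10 (organolithium addition and translactonisation). Over-addition, enolisation of the lactone or attack on the esters can erode the yield. The fallback makes the ketone by a neutral Fukuyama coupling; it sets out from 17 (with 8) and comes back at 21. Me2AlSEt (from AlMe3 and EtSH, CH2Cl2, 0 °C) opens the lactone of 17 as its S-ethyl thioester, and the C3 alkoxide re-closes onto the methyl ester to give the thioester lactone F7. Iodide 8 with Zn dust and LiCl in THF gives the alkylzinc iodide F8. PdCl2(PPh3)2 in toluene/THF at rt couples F8 with F7 to give 21 without any strong base.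

**Further compounds**
F1 | step 12 | tert-butyl 2-[(2S,3S)-4-{5-[(3R)-3-(tert-butyldiphenylsilyloxy)butyl]furan-2-yl}-3-{2-[methoxy(methyl)amino]-2-oxoethyl}-5-oxooxolan-2-yl]acetate | CON(C)C(=O)C[C@@H]1[C@H](CC(=O)OC(C)(C)C)OC(=O)C1c1ccc(CC[C@@H](C)O[Si](c2ccccc2)(c2ccccc2)C(C)(C)C)o1
F2 | step 12 | 2-[(2S,3S)-4-{5-[(3R)-3-(tert-butyldiphenylsilyloxy)butyl]furan-2-yl}-3-{2-[methoxy(methyl)amino]-2-oxoethyl}-5-oxooxolan-2-yl]acetic acid | CON(C)C(=O)C[C@@H]1[C@H](CC(=O)O)OC(=O)C1c1ccc(CC[C@@H](C)O[Si](c2ccccc2)(c2ccccc2)C(C)(C)C)o1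
F3 | step 12 | (2R)-but-3-en-2-yl ester of F2 | CON(C)C(=O)C[C@@H]1[C@H](CC(=O)O[C@H](C)C=C)OC(=O)C1c1ccc(CC[C@@H](C)O[Si](c2ccccc2)(c2ccccc2)C(C)(C)C)o1
F4 | step 12 | (2R)-but-3-en-2-yl 2-[(2S,3S)-4-{5-[(3R)-3-(tert-butyldiphenylsilyloxy)butyl]furan-2-yl}-5-oxo-3-(2-oxobut-3-en-1-yl)oxolan-2-yl]acetate | C=CC(=O)C[C@@H]1[C@H](CC(=O)O[C@H](C)C=C)OC(=O)C1c1ccc(CC[C@@H](C)O[Si](c2ccccc2)(c2ccccc2)C(C)(C)C)o1
F5 | step 12 | 7,8-didehydro analogue of 24 (macrocyclic enone) | C[C@@H]1C=CC(=O)C[C@@H]2[C@H](CC(=O)O1)OC(=O)C2c1ccc(CC[C@@H](C)O[Si](c3ccccc3)(c3ccccc3)C(C)(C)C)o1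
F6 | step 13 | Cα-(phenylselanyl) derivative of 24 | C[C@@H]1CCC(=O)C[C@@H]2[C@H](CC(=O)O1)OC(=O)C2([Se]c3ccccc3)c1ccc(CC[C@@H](C)O[Si](c3ccccc3)(c3ccccc3)C(C)(C)C)o1
F7 | step 10 | tert-butyl 2-[(2S,3S)-4-{5-[(3R)-3-(tert-butyldiphenylsilyloxy)butyl]furan-2-yl}-3-[2-(ethylsulfanyl)-2-oxoethyl]-5-oxooxolan-2-yl]acetate | CCSC(=O)C[C@@H]1[C@H](CC(=O)OC(C)(C)C)OC(=O)C1c1ccc(CC[C@@H](C)O[Si](c2ccccc2)(c2ccccc2)C(C)(C)C)o1
F8 | step 10 | {(3R)-3-[(tert-butyldimethylsilyl)oxy]butyl}zinc iodide | C[C@@H](O[Si](C)(C)C(C)(C)C)CC[Zn]I
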